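## Retrosynthetic overview
1. Ring C is formed last by closing the aryl–oxygen bond O1–C8a. The flavone goes back to the open 1,3-diketone ArA–CO–CH2–CO–ArB, whose ring A has a plain C–H where O1 will sit.
2. The diketone is cut at C3–C4 (Claisen). The ring B methyl ketone is the enolate partner, and methyl 2,3-dimethoxybenzoate supplies ring A and C4 as the acyl donor.
3. The ring B ketone comes from 1,2,4,5-tetramethoxybenzene by ortho-lithiation and acetylation.
4. Rings A and B are bought with all six methoxy groups in place, so no protecting groups and no late O-methylation are needed.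

Assumption: the target has no stereocentre, and ring B is symmetric about its C1'–C4' axis so there are no atropisomers; it is one achiral compound and needs no stereocontrol.

## Route

Step 1
Reactants: 1 1,2,4,5-tetramethoxybenzene
Product: 4 1-(2,3,5,6-tetramethoxyphenyl)ethan-1-one, via aryllithium 2 (not isolated), via lithium hemiaminalate 3 (not isolated)
Conditions: n-BuLi (1.05 equiv), THF, 0 °C to rt, 1 h; MeC(O)N(OMe)Me (1.3 equiv), −78 °C to 0 °C; 1 M HCl
Reagents that add atoms: N-methoxy-N-methylacetamide, CC(=O)N(C)OC; n-butyllithium, [Li]CCCC (supplies only the lithium of 2 and 3)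
Why: Directed ortho-metalation followed by Weinreb ketone synthesis: the two ring C–H bonds of 1 are equivalent and each lies between two methoxy groups, so a single aryllithium forms, and the chelated adduct 3 cannot collapse before the acid quench, which stops the addition at the ketone; no stereocentre remains in 4.

Step 2
Reactants: 4 1-(2,3,5,6-tetramethoxyphenyl)ethan-1-one; 5 methyl 2,3-dimethoxybenzoate (1.2 equiv)
Product: 7 1-(2,3-dimethoxyphenyl)-3-(2,3,5,6-tetramethoxyphenyl)propane-1,3-dione, via sodium diketonate 6 (not isolated)
Conditions: NaH (2.5 equiv), THF, reflux, 4 h; 1 M HCl, 0 °C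
Reagents that add atoms: sodium hydride, [Na+].[H-] (supplies only the sodium of 6)
Why: Crossed Claisen condensation: 5 cannot enolise, the carbonyl group of 4 is shielded by two ortho methoxy groups so 4 acts only as the enolate partner, and irreversible deprotonation to diketonate 6 drives the equilibrium; no stereocentre is formed.

Step 3
Reactants: 7 1-(2,3-dimethoxyphenyl)-3-(2,3,5,6-tetramethoxyphenyl)propane-1,3-dione
Product: 8 5,6-dimethoxy-2-(2,3,5,6-tetramethoxyphenyl)-4H-chromen-4-one (5,6,2',3',5',6'-hexamethoxyflavone)
Conditions: Pd(OAc)2 (10 mol %), N-acetylglycine (20 mol %), KOAc (20 mol %), PhCO3t-Bu (1.5 equiv), PhCF3, 100 °C, N2, 16 h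
Reagents that add atoms: none
Why: Proposed new method: enol-directed dehydrogenative C(aryl)–H/O–H cyclisation, in which the enolate of 7 binds divalent palladium through the oxygen next to ring B and opens its O,O-chelate by rotation about C3–C4, so that the only free ortho C–H of ring A (para to a methoxy group, ortho to the acyl group) is cleaved by acetylglycinate-assisted concerted metalation–deprotonation to a seven-membered oxapalladacycle, the perester oxidises this by two electrons to tetravalent palladium, and C(aryl)–O reductive elimination closes ring C while the benzoate and tert-butoxide left on divalent palladium take up the two protons of the next substrate molecule; C-arylation would need a four-membered ring, ring B has no ortho C–H, a two-electron perester spares the easily oxidised ring B, and the non-polar solvent with only catalytic acetate suppresses base-induced displacement of an ortho methoxy group; the closest known reaction types are the palladium-catalysed carboxylate-directed C–H lactonisation of biaryl-2-carboxylic acids (same palladacycle size, the enolate being a vinylogous carboxylate) and the phenol-directed C–H/C–O cyclisation of 2-arylphenols to dibenzofurans with a perester oxidant; no stereocentre is formed.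

## Compound list
1 | 1,2,4,5-tetramethoxybenzene | COc1cc(OC)c(OC)cc1OC | starting material
2 | (2,3,5,6-tetramethoxyphenyl)lithium | [Li]c1c(OC)c(OC)cc(OC)c1OC | intermediate
3 | lithium 1-[methoxy(methyl)amino]-1-(2,3,5,6-tetramethoxyphenyl)ethan-1-olate (racemic; centre lost on collapse) | CC([O-])(N(C)OC)c1c(OC)c(OC)cc(OC)c1OC.[Li+] | intermediate
4 | 1-(2,3,5,6-tetramethoxyphenyl)ethan-1-one | CC(=O)c1c(OC)c(OC)cc(OC)c1OC | intermediate
5 | methyl 2,3-dimethoxybenzoate | COC(=O)c1cccc(OC)c1OC | starting material
6 | sodium (Z)-3-(2,3-dimethoxyphenyl)-3-oxo-1-(2,3,5,6-tetramethoxyphenyl)prop-1-en-1-olate | [O-]/C(=C\C(=O)c1cccc(OC)c1OC)c1c(OC)c(OC)cc(OC)c1OC.[Na+] | intermediate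
7 | 1-(2,3-dimethoxyphenyl)-3-(2,3,5,6-tetramethoxyphenyl)propane-1,3-dione (largely enolised) | COc1cccc(C(=O)CC(=O)c2c(OC)c(OC)cc(OC)c2OC)c1OC | intermediate
8 | 5,6-dimethoxy-2-(2,3,5,6-tetramethoxyphenyl)-4H-chromen-4-one (achiral) | COc1cc(OC)c(OC)c(-c2cc(=O)c3c(OC)c(OC)ccc3o2)c1OC | target

## Step count and risks
Total steps: 3. Longest linear sequence: 3 (1 → 4 → 7 → 8).

The three steps most likely to fail are, in order, step 3, step 2 and step 1.

**Step 3, the proposed cyclisation, is the greatest risk.**
- Failure modes: palladium may be trapped as an inert bis(diketonate) chelate, ring B may be oxidised towards a quinone, C3 may be oxygenated, or the aryl–palladium bond may eliminate with benzoate instead of the enolate oxygen.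
- The fallback uses only known chemistry. It sets out from ketone 4 and comes back to the route at target 8.
- Commercial 2,3-dimethoxybenzaldehyde is brominated para to its 3-methoxy group with NBS in DMF to give 6-bromo-2,3-dimethoxybenzaldehyde F1.
- Aldol addition of 4 (LiN(i-Pr)2, THF, −78 °C) to F1 gives racemic 3-(6-bromo-2,3-dimethoxyphenyl)-3-hydroxy-1-(2,3,5,6-tetramethoxyphenyl)propan-1-one F2.
- Dess–Martin periodinane oxidises this to 1-(6-bromo-2,3-dimethoxyphenyl)-3-(2,3,5,6-tetramethoxyphenyl)propane-1,3-dione F3.
- The established intramolecular Ullmann-type O-arylation of the enolate (CuI 10 mol %, 1,10-phenanthroline 20 mol %, K2CO3, 1,4-dioxane, 90 °C) closes the same O1–C8a bond to give 8.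

**Step 2 is the second risk.**
- Failure mode: the enolate of the hindered, electron-rich ketone may react sluggishly with the ester, so conversion stalls.
- The fallback replaces acyl substitution by carbonyl addition plus oxidation. It sets out from 4 and comes back at diketone 7.
- Aldol addition of 4 (LiN(i-Pr)2, THF, −78 °C) to commercial 2,3-dimethoxybenzaldehyde gives racemic 3-(2,3-dimethoxyphenyl)-3-hydroxy-1-(2,3,5,6-tetramethoxyphenyl)propan-1-one F4.
- Dess–Martin periodinane in CH2Cl2 oxidises F4 to 7.

**Step 1 is the third risk.**
- Failure mode: the hindered, basic aryllithium may deprotonate the acetamide instead of adding to it, returning 1.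
- The fallback uses a non-enolisable electrophile and then adjusts the carbon count and oxidation level. It sets out from aryllithium 2 and comes back at ketone 4.
- Quenching 2 with DMF, then 1 M HCl, gives 2,3,5,6-tetramethoxybenzaldehyde F5.
- MeMgBr in THF at 0 °C gives racemic 1-(2,3,5,6-tetramethoxyphenyl)ethan-1-ol F6.
- Dess–Martin periodinane oxidises F6 to 4.

## Further compounds
F1 | step 3 | 6-bromo-2,3-dimethoxybenzaldehyde | COc1ccc(Br)c(C=O)c1OC
F2 | step 3 | 3-(6-bromo-2,3-dimethoxyphenyl)-3-hydroxy-1-(2,3,5,6-tetramethoxyphenyl)propan-1-one (racemic) | COc1ccc(Br)c(C(O)CC(=O)c2c(OC)c(OC)cc(OC)c2OC)c1OC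
F3 | step 3 | 1-(6-bromo-2,3-dimethoxyphenyl)-3-(2,3,5,6-tetramethoxyphenyl)propane-1,3-dione | COc1ccc(Br)c(C(=O)CC(=O)c2c(OC)c(OC)cc(OC)c2OC)c1OC
F4 | step 2 | 3-(2,3-dimethoxyphenyl)-3-hydroxy-1-(2,3,5,6-tetramethoxyphenyl)propan-1-one (racemic) | COc1cccc(C(O)CC(=O)c2c(OC)c(OC)cc(OC)c2OC)c1OC
F5 | step 1 | 2,3,5,6-tetramethoxybenzaldehyde | O=Cc1c(OC)c(OC)cc(OC)c1OC
F6 | step 1 | 1-(2,3,5,6-tetramethoxyphenyl)ethan-1-ol (racemic) | CC(O)c1c(OC)c(OC)cc(OC)c1OC
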